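**Strategy.** Everything rests on cutting the C1''–C2'' bond between the benzylic CH2 on C3' of ring B (the 2-aryl ring) and the olefinic CH of the side chain (C1''–C8'' counted from the ring). The key step exploits the (E)-trisubstituted C2''=C3''(CH3) olefin: it is written onto a terminal alkyne, 2-methylhept-6-yn-2-ol, by Zr-catalysed syn-methylalumination, and the resulting (E)-alkenylalane is coupled in the same pot with an ortho-silyloxybenzyl bromide under Pd(0). One operation thus installs the C3'' methyl, fixes the olefin geometry and forms C1''–C2''. The aryl bromide left in the product becomes a boronic acid, whose Rh-catalysed asymmetric 1,4-addition to a 5,7-disilylated chromone builds the chromanone and sets C2 as S.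

Key step: step 4

Remark: the sense of induction of the (S)-bisphosphine–Rh catalyst on the chromone is taken to follow that on simple cyclic enones, which corresponds to 2S here; the (R)-ligand is the remedy if the sense proves opposite.

**Step 1**
Reactants: 1 methyl hex-5-ynoate
Product: 2 2-methylhept-6-yn-2-ol
Conditions: MeMgBr (3 equiv), THF, 0 °C → rt; aq. NH4Cl
Reagents that add atoms: methylmagnesium bromide, C[Mg]Br
Why: double Grignard addition to the ester should give the tertiary carbinol, since ester addition at 0 °C outruns metalation of the alkyne C–H and any acetylide is reprotonated on work-up.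

**Step 2**
Reactants: 3 4-bromo-2-methylphenol
Product: 4 (4-bromo-2-methylphenoxy)(tert-butyl)dimethylsilane
Conditions: TBSCl, imidazole, DMF, rt
Reagents that add atoms: tert-butyldimethylsilyl chloride, C[Si](C)(Cl)C(C)(C)C
Why: imidazole-mediated O-silylation of a phenol gives an aryl silyl ether that should survive the radical, organoaluminium and organolithium steps and fall to fluoride at the end.

**Step 3**
Reactants: 4 (4-bromo-2-methylphenoxy)(tert-butyl)dimethylsilane
Product: 5 [4-bromo-2-(bromomethyl)phenoxy](tert-butyl)dimethylsilane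
Conditions: NBS (1.05 equiv), AIBN (cat.), PhCF3, 80 °C
Reagents that add atoms: N-bromosuccinimide, O=C1CCC(=O)N1Br
Why: Wohl–Ziegler bromination should take the only benzylic C–H bonds, those of the ring methyl, while the non-polar radical conditions disfavour ionic ring bromination.

**Step 4**
Reactants: 2 2-methylhept-6-yn-2-ol; 5 [4-bromo-2-(bromomethyl)phenoxy](tert-butyl)dimethylsilane
Product: 7 (6E)-8-{5-bromo-2-[(tert-butyldimethylsilyl)oxy]phenyl}-2,6-dimethyloct-6-en-2-ol, via (E)-alkenylalane 6 (not isolated)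
Conditions: 2 (1.3 equiv), Me3Al (3 equiv), Cp2ZrCl2 (0.25 equiv), CH2Cl2, 0 °C → rt; excess Me3Al and solvent removed in vacuo; then 5 (1.0 equiv), Pd(PPh3)4 (5 mol%), THF, rt; aq. Rochelle salt
Reagents that add atoms: trimethylaluminium, C[Al](C)C
Why: Me3Al first caps the hydroxyl of 2 as its dimethylaluminium alkoxide, then Cp2ZrCl2/Me3Al adds CH3–Al syn across the terminal alkyne with Al on the terminal carbon to give alkenylalane 6; Pd(0) inserts into the benzylic C–Br bond of 5, the alkenyl group passes from Al to Pd with retention, and reductive elimination forms the CH2–CH= bond. The closest known reaction type is the Negishi Zr-catalysed carboalumination run in one pot with the Pd- or Ni-catalysed cross-coupling of alkenylalanes with benzylic halides, as used for prenylated arenes and quinones. No ring is closed. No stereocentre is formed; the E geometry of C6=C7 is fixed by the syn mode and terminal-Al regiochemistry of the carbometalation and should be carried through the coupling unchanged. The step needs chemoselectivity for the benzylic over the aryl C–Br bond, which is secured because SN2-type oxidative addition of Pd(PPh3)4 to a benzylic bromide at room temperature is far faster than insertion into the electron-rich para-silyloxy aryl bromide. It also needs alkenyl rather than methyl transfer from aluminium, which is intrinsic to alkenyl(dimethyl)alanes and is helped by stripping the excess Me3Al before the coupling.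

**Step 5**
Reactants: 7 (6E)-8-{5-bromo-2-[(tert-butyldimethylsilyl)oxy]phenyl}-2,6-dimethyloct-6-en-2-ol
Product: 9 {4-[(tert-butyldimethylsilyl)oxy]-3-[(2E)-7-hydroxy-3,7-dimethyloct-2-en-1-yl]phenyl}boronic acid, via aryllithium 8 (not isolated)
Conditions: n-BuLi (2.2 equiv), THF, −78 °C; B(OiPr)3 (3 equiv), −78 °C → rt; aq. NH4Cl (pH 5–6), 0 °C
Reagents that add atoms: triisopropyl borate, CC(C)OB(OC(C)C)OC(C)C; water, O
Why: after the first equivalent of base has taken the hydroxyl proton, bromine–lithium exchange at −78 °C should give the aryllithium, which is trapped by the borate and hydrolysed to the boronic acid under mildly acidic conditions that spare the silyl ether, the olefin and the tertiary alcohol.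

**Step 6**
Reactants: 10 5,7-dihydroxy-4H-chromen-4-one
Product: 11 5,7-bis[(tert-butyldimethylsilyl)oxy]-4H-chromen-4-one
Conditions: TBSCl (3 equiv), imidazole (6 equiv), DMAP (cat.), DMF, 50 °C
Reagents that add atoms: tert-butyldimethylsilyl chloride, C[Si](C)(Cl)C(C)(C)C
Why: exhaustive O-silylation, with gentle warming for the hydrogen-bonded 5-OH, removes both acidic phenols and should make the chromone soluble and compatible with the rhodium catalyst.

**Step 7**
Reactants: 9 {4-[(tert-butyldimethylsilyl)oxy]-3-[(2E)-7-hydroxy-3,7-dimethyloct-2-en-1-yl]phenyl}boronic acid; 11 5,7-bis[(tert-butyldimethylsilyl)oxy]-4H-chromen-4-one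
Product: 12 (2S)-5,7-bis[(tert-butyldimethylsilyl)oxy]-2-{4-[(tert-butyldimethylsilyl)oxy]-3-[(2E)-7-hydroxy-3,7-dimethyloct-2-en-1-yl]phenyl}-2,3-dihydro-4H-chromen-4-one
Conditions: [Rh(OH)((S)-MeO-F12-BIPHEP)]2 (3 mol% Rh), 9 (1.5 equiv), toluene/H2O (10:1), 25 °C
Reagents that add atoms: none
Why: in this Hayashi–Miyaura asymmetric 1,4-addition the aryl–Rh(I) species formed by transmetalation should add across C2=C3 of the chromone and water protonates the rhodium enolate at C3, the C2 stereocentre being set by the chiral bisphosphine, whose (S) form is expected to deliver the aryl group to the enone face that gives 2S.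

**Step 8**
Reactants: 12 (2S)-5,7-bis[(tert-butyldimethylsilyl)oxy]-2-{4-[(tert-butyldimethylsilyl)oxy]-3-[(2E)-7-hydroxy-3,7-dimethyloct-2-en-1-yl]phenyl}-2,3-dihydro-4H-chromen-4-one
Product: 13 (2S)-5,7-dihydroxy-2-{4-hydroxy-3-[(2E)-7-hydroxy-3,7-dimethyloct-2-en-1-yl]phenyl}-2,3-dihydro-4H-chromen-4-one (CNP0161524.1)
Conditions: TBAF/AcOH (1:1, 4 equiv), THF, 0 °C → rt
Reagents that add atoms: none
Why: buffered fluoride should cleave the three aryl silyl ethers without touching the tertiary alcohol or the olefin, and the acetic acid keeps the phenols protonated so that the flavanone does not open to the chalcone and C2 keeps its configuration.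

**Compound list**

1 | methyl hex-5-ynoate | C#CCCCC(=O)OC | starting material
2 | 2-methylhept-6-yn-2-ol | C#CCCCC(C)(C)O | intermediate
3 | 4-bromo-2-methylphenol | Cc1cc(Br)ccc1O | starting material
4 | (4-bromo-2-methylphenoxy)(tert-butyl)dimethylsilane | Cc1cc(Br)ccc1O[Si](C)(C)C(C)(C)C | intermediate
5 | [4-bromo-2-(bromomethyl)phenoxy](tert-butyl)dimethylsilane | BrCc1cc(Br)ccc1O[Si](C)(C)C(C)(C)C | intermediate
6 | dimethyl{(1E)-6-[(dimethylalumanyl)oxy]-2,6-dimethylhept-1-en-1-yl}alumane (formed in the flask) | C/C(=C\[Al](C)C)CCCC(C)(C)O[Al](C)C | intermediate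
7 | (6E)-8-{5-bromo-2-[(tert-butyldimethylsilyl)oxy]phenyl}-2,6-dimethyloct-6-en-2-ol | C/C(=C\Cc1cc(Br)ccc1O[Si](C)(C)C(C)(C)C)CCCC(C)(C)O | intermediate
8 | {4-[(tert-butyldimethylsilyl)oxy]-3-[(2E)-7-(lithiooxy)-3,7-dimethyloct-2-en-1-yl]phenyl}lithium (formed in the flask) | C/C(=C\Cc1cc([Li])ccc1O[Si](C)(C)C(C)(C)C)CCCC(C)(C)O[Li] | intermediate
9 | {4-[(tert-butyldimethylsilyl)oxy]-3-[(2E)-7-hydroxy-3,7-dimethyloct-2-en-1-yl]phenyl}boronic acid | C/C(=C\Cc1cc(B(O)O)ccc1O[Si](C)(C)C(C)(C)C)CCCC(C)(C)O | intermediate
10 | 5,7-dihydroxy-4H-chromen-4-one | O=c1ccoc2cc(O)cc(O)c12 | starting material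
11 | 5,7-bis[(tert-butyldimethylsilyl)oxy]-4H-chromen-4-one | O=c1ccoc2cc(O[Si](C)(C)C(C)(C)C)cc(O[Si](C)(C)C(C)(C)C)c12 | intermediate
12 | (2S)-5,7-bis[(tert-butyldimethylsilyl)oxy]-2-{4-[(tert-butyldimethylsilyl)oxy]-3-[(2E)-7-hydroxy-3,7-dimethyloct-2-en-1-yl]phenyl}-2,3-dihydro-4H-chromen-4-one | C/C(=C\Cc1cc([C@@H]2CC(=O)c3c(O[Si](C)(C)C(C)(C)C)cc(O[Si](C)(C)C(C)(C)C)cc3O2)ccc1O[Si](C)(C)C(C)(C)C)CCCC(C)(C)O | intermediate
13 | (2S)-5,7-dihydroxy-2-{4-hydroxy-3-[(2E)-7-hydroxy-3,7-dimethyloct-2-en-1-yl]phenyl}-2,3-dihydro-4H-chromen-4-one | C/C(=C\Cc1cc([C@@H]2CC(=O)c3c(O)cc(O)cc3O2)ccc1O)CCCC(C)(C)O | target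

**Count**

Total steps: 8. Longest linear sequence: 6 steps (steps 2, 3, 4, 5, 7, 8, from compound 3).

**Steps most likely to fail**

Step 4. The palladium may also insert into the aryl C–Br bond, methyl instead of alkenyl may be transferred from aluminium, or the benzylic bromide may homocouple. The fallback sets out from 2 and 5 and comes back at 7, with the polarity of the coupling reversed. Alkyne 2 is carboaluminated as before to 6, and the alane is quenched with iodine (THF, −30 °C → 0 °C) to give (E)-7-iodo-2,6-dimethylhept-6-en-2-ol F1. Bromide 5 is converted with zinc dust and LiCl in THF into {5-bromo-2-[(tert-butyldimethylsilyl)oxy]benzyl}zinc bromide F2. Negishi coupling of F1 with F2 (Pd(PPh3)4, THF, rt, one extra equivalent of F2 for the hydroxyl proton) should form the same bond and give 7. Here the sp2 partner is an alkenyl iodide that undergoes oxidative addition far faster than the aryl bromide, and no methyl–aluminium species is present.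

Step 7. Carbometalation of the electron-rich, vinylogous-ester-like chromone may be slow, so that protodeboronation of 9 takes over, or the facial selectivity may be insufficient. The fallback sets out from 9 and 11 and comes back at 12, with the stereocentre secured by kinetic resolution instead of asymmetric addition. The more active achiral diene catalyst [Rh(OH)(cod)]2 (dioxane/H2O, 50 °C) should give racemic 5,7-bis[(tert-butyldimethylsilyl)oxy]-2-{4-[(tert-butyldimethylsilyl)oxy]-3-[(2E)-7-hydroxy-3,7-dimethyloct-2-en-1-yl]phenyl}-2,3-dihydro-4H-chromen-4-one F3. Noyori–Ikariya asymmetric transfer hydrogenation (RuCl(p-cymene)[(R,R)-TsDPEN], HCO2H/Et3N, rt, stopped near half conversion) should reduce the 2R ketone preferentially to the cis alcohol (2R,4R)-5,7-bis[(tert-butyldimethylsilyl)oxy]-2-{4-[(tert-butyldimethylsilyl)oxy]-3-[(2E)-7-hydroxy-3,7-dimethyloct-2-en-1-yl]phenyl}-3,4-dihydro-2H-chromen-4-ol F4. The unreacted 2S ketone 12 is separated from F4 by chromatography.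

Step 5. Proton transfer from the doubly activated benzylic-allylic CH2 to the aryllithium, or protodeboronation during the aqueous isolation, may erode the boronic acid. The fallback sets out from 7 and comes back at 9 without any organolithium. Miyaura borylation (B2pin2, PdCl2(dppf), KOAc, dioxane, 80 °C) should give (6E)-8-{2-[(tert-butyldimethylsilyl)oxy]-5-(4,4,5,5-tetramethyl-1,3,2-dioxaborolan-2-yl)phenyl}-2,6-dimethyloct-6-en-2-ol F5, which is purified on silica. Oxidative cleavage of the pinacol ester (NaIO4, NH4OAc, acetone/H2O, rt) then releases 9.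

**Further compounds**

F1 | step 4 | (E)-7-iodo-2,6-dimethylhept-6-en-2-ol | C/C(=C\I)CCCC(C)(C)O
F2 | step 4 | {5-bromo-2-[(tert-butyldimethylsilyl)oxy]benzyl}zinc bromide | Br[Zn]Cc1cc(Br)ccc1O[Si](C)(C)C(C)(C)C
F3 | step 7 | racemic 5,7-bis[(tert-butyldimethylsilyl)oxy]-2-{4-[(tert-butyldimethylsilyl)oxy]-3-[(2E)-7-hydroxy-3,7-dimethyloct-2-en-1-yl]phenyl}-2,3-dihydro-4H-chromen-4-one | C/C(=C\Cc1cc(C2CC(=O)c3c(O[Si](C)(C)C(C)(C)C)cc(O[Si](C)(C)C(C)(C)C)cc3O2)ccc1O[Si](C)(C)C(C)(C)C)CCCC(C)(C)O
F4 | step 7 | (2R,4R)-5,7-bis[(tert-butyldimethylsilyl)oxy]-2-{4-[(tert-butyldimethylsilyl)oxy]-3-[(2E)-7-hydroxy-3,7-dimethyloct-2-en-1-yl]phenyl}-3,4-dihydro-2H-chromen-4-ol | C/C(=C\Cc1cc([C@H]2C[C@@H](O)c3c(O[Si](C)(C)C(C)(C)C)cc(O[Si](C)(C)C(C)(C)C)cc3O2)ccc1O[Si](C)(C)C(C)(C)C)CCCC(C)(C)O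
F5 | step 5 | (6E)-8-{2-[(tert-butyldimethylsilyl)oxy]-5-(4,4,5,5-tetramethyl-1,3,2-dioxaborolan-2-yl)phenyl}-2,6-dimethyloct-6-en-2-ol | C/C(=C\Cc1cc(B2OC(C)(C)C(C)(C)O2)ccc1O[Si](C)(C)C(C)(C)C)CCCC(C)(C)O
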